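The beta flask was slow, and I took that as a gift: after 25.0 min it still held 36% of its D, so its readings could serve as a clock.

| setting | beta | green | red | amber | blue |
|---|---|---|---|---|---|
| D | 0.54 M | 0.80 M | 0.80 M | 0.80 M | 0.80 M |
| Q | 0.30 equiv | 0.300 equiv | 0.500 equiv | 0.800 equiv | 1.00 equiv |
| remark | run made earlier |  |  |  |  |
| time |  | 40 min | 40 min | 40 min | 40 min |

beta run (percent of the D charged)

| time / min | J / % | D / % |
|---|---|---|
| 6.00 | 17 | 76 |
| 12.0 | 31 | 61 |
| 20.0 | 46 | 41 |
| 25.0 | 53 | 36 |

(readings scatter by 1.5 percentage points)

- the numbers in the tables scatter by 1.5 percentage points (one standard deviation)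
- "hardly changes" means that all values lie within two and a half points (for a concentration: within two and a half percent of the largest)

- [J] at the end for green, red, amber, blue, in this order
- the shape of the row from first to last (hardly changes / rises, then falls / falls all the way / rises all the way / falls, then rises)

I read that clock in beta in two ways, first from the fall of D, with k_D the first-order rate constant of that fall:

k_D = −ln(D left)/t = 0.0409 min⁻¹, half-life 17.0 min

The second way was from the rise of J, scaling k_D by the selectivity, the share of lost D found as J:

k_J = k_D × J/(D lost) = 0.0338 min⁻¹, t_J = ln(2)/k_J = 20.5 min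

I called t_J the half-life D would have if making J were its one exit. In beta the two parted, t_J being longer than the D half-life, and the D clock was the one that cheated, since at 25.0 min it counted 11 percentage points of the charge that read as neither D nor J. The J clock of beta, reckoned afresh from the reading at 6.00 min, gave 21.4 min, close to the first.

One level of Q cannot say which exit uses Q. I assumed that the J clock ignores Q and that the side exit is first order in Q, and so, with Q held at its charge, pseudo-first-order in D:

k_S = (k_D − k_J)/[Q] = 7.23 × 10⁻⁴ M⁻¹ s⁻¹, k = k_J + k_S[Q]

[J] = [D charged] × (k_J/k) × (1 − exp(−kt))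

green: k = 0.0442 min⁻¹, [J] = 0.508 M

blue: k = 0.0685 min⁻¹, [J] = 0.370 M

So my row fell from green to blue. The forecast differed: reasoning that “first order in D and Q acts as a catalyst”, it gave 0.6 M, 0.64 M, 0.645 M and 0.648 M, a row that rises all the way.

The flasks gave 0.495 M, 0.440 M, 0.370 M and 0.331 M; the row falls all the way.

    D → J (k = 5.60 × 10⁻⁴ s⁻¹)
    D + Q → E (k = 0.00130 M⁻¹ s⁻¹)
    Q + E → G (k = 2.70 × 10⁻⁴ M⁻¹ s⁻¹)
    E ⇌ Z (K = 4.70, k = 4.40 × 10⁻⁵ s⁻¹)
    G ⇌ X (K = 1.20, k = 2.90 × 10⁻⁵ s⁻¹)

Blue, with the step D + Q → E left out, ended at 0.591 M rather than 0.331 M. I read the J clock again over the second half of green and of blue, from 20.0 min to 40.0 min. Green gave t_J = 20.7 min, and blue, with 3.33 times the equivalents of Q, gave 20.9 min.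

The earlier runs and the new flask were computed from invented constants, and the scatter is random.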